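**Assumptions:** The target, 3-docosyl-1H-pyrrole-2-carbaldehyde, has no stereocentre, so it is achiral and no stereocontrol is needed. 3-Bromo-1H-pyrrole-2-carbaldehyde, 1-docosene and 9-BBN (0.5 M in THF) are taken as catalogue materials.

## Retrosynthetic overview

1. Target 7 ⇐ N-Boc compound 6 by unmasking the N–H last.
2. 6 ⇐ C3(sp2)–C(sp3) disconnection by B-alkyl Suzuki–Miyaura coupling: bromide 2 + B-docosyl-9-BBN 5.
3. 5 ⇐ anti-Markovnikov hydroboration of 1-docosene 3 with 9-BBN 4; 2 ⇐ Boc protection of bromoaldehyde 1.
4. No ring is formed: the pyrrole is bought with CHO at C2 and Br at C3, which fixes the regiochemistry.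

## Route

**Step 1**
Reactants: 1 3-bromo-1H-pyrrole-2-carbaldehyde
Product: 2 tert-butyl 3-bromo-2-formyl-1H-pyrrole-1-carboxylate
Conditions: Boc2O (1.2 equiv), DMAP (0.1 equiv), MeCN, rt, 2 h
Reagents that add atoms: di-tert-butyl dicarbonate, CC(C)(C)OC(=O)OC(=O)OC(C)(C)C
Why: DMAP-catalysed N-acylation (Boc protection) of the acidic 2-formylpyrrole N–H prevents pyrrolide formation under the basic coupling conditions and makes the C3–Br bond more electron-poor for oxidative addition.

**Step 2**
Reactants: 2 tert-butyl 3-bromo-2-formyl-1H-pyrrole-1-carboxylate; 3 1-docosene; 4 9-borabicyclo[3.3.1]nonane (9-BBN)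
Product: 6 tert-butyl 3-docosyl-2-formyl-1H-pyrrole-1-carboxylate, via B-docosyl-9-BBN 5 (not isolated)
Conditions: 3 (1.5 equiv), 4 (0.5 M in THF, 1.4 equiv), THF, 0 °C → rt, 6 h; then 2 (1.0 equiv), Pd(dppf)Cl2·CH2Cl2 (5 mol%), powdered K3PO4 (3 equiv), DMF/THF, 50 °C, 12 h; aqueous work-up
Reagents that add atoms: none
Why: Anti-Markovnikov hydroboration gives the primary alkylborane with no B–H left over (alkene in excess), and the B-alkyl Suzuki–Miyaura coupling then joins it to the C3–Br bond activated by the ortho formyl group, with the wide-bite-angle dppf ligand favouring reductive elimination over β-hydride elimination.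

**Step 3**
Reactants: 6 tert-butyl 3-docosyl-2-formyl-1H-pyrrole-1-carboxylate
Product: 7 3-docosyl-1H-pyrrole-2-carbaldehyde
Conditions: K2CO3 (0.5 equiv), MeOH/THF (1:1), rt, 2 h
Reagents that add atoms: none
Why: The N-Boc group on a 2-formylpyrrole is an activated, azolide-like carbamate that is cleaved by mild base-catalysed methanolysis (transacylation to methoxide), leaving the non-enolisable aldehyde and the alkyl chain untouched.

## Compound list

1 | 3-bromo-1H-pyrrole-2-carbaldehyde | O=Cc1[nH]ccc1Br | starting material
2 | tert-butyl 3-bromo-2-formyl-1H-pyrrole-1-carboxylate | CC(C)(C)OC(=O)n1ccc(Br)c1C=O | intermediate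
3 | 1-docosene (docos-1-ene) | C=CCCCCCCCCCCCCCCCCCCCC | starting material
4 | 9-borabicyclo[3.3.1]nonane (9-BBN, used as 0.5 M THF solution) | B1C2CCCC1CCC2 | starting material
5 | B-docosyl-9-BBN (9-docosyl-9-borabicyclo[3.3.1]nonane) | CCCCCCCCCCCCCCCCCCCCCCB1C2CCCC1CCC2 | intermediate (not isolated)
6 | tert-butyl 3-docosyl-2-formyl-1H-pyrrole-1-carboxylate | CCCCCCCCCCCCCCCCCCCCCCc1ccn(C(=O)OC(C)(C)C)c1C=O | intermediate
7 | 3-docosyl-1H-pyrrole-2-carbaldehyde | CCCCCCCCCCCCCCCCCCCCCCc1cc[nH]c1C=O | target

## Summary

Total step count: 3 (the hydroboration is run in the same flask as the coupling in step 2).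
Longest linear sequence: 3 steps (1 → 2 → 6 → 7).

## Steps most likely to fail, with fallbacks

The route has only three steps, so all three are ranked, most risky first.

**Step 2 (most risky).** Transfer of an sp3 alkyl group to a hindered, ortho-formyl pyrrolyl-palladium species can lose out to β-hydride elimination or protodebromination. The alkylborane may also slowly reduce the aldehyde, and part of the Boc group may fall off under the basic conditions. Premature Boc loss after coupling is harmless, because it gives 7 directly. The fallback sets out from 2 and returns at 6. It replaces the sp3 coupling by an sp coupling followed by saturation. 1-Docosyne F1 is made by alkylating lithium acetylide–ethylenediamine complex with commercial 1-bromoicosane in DMSO at rt. Sonogashira coupling of 2 with it (Pd(PPh3)2Cl2, CuI, Et3N, THF, 50 °C) gives tert-butyl 3-(docos-1-yn-1-yl)-2-formyl-1H-pyrrole-1-carboxylate F2. Hydrogenation of the triple bond (H2 1 atm, 10% Pd/C, EtOAc, rt, stopped after 2 equiv of H2) then gives 6.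

**Step 1 (second).** The N-Boc-2-formylpyrrole is an activated carbamate next to two ortho substituents. Acylation may be slow, and the product may shed Boc on silica or on storage. The fallback sets out from 1 and returns at 7. It drops protection altogether: unprotected 1 is coupled directly with borane 5 (generated from 3 and 4 as in step 2) using a catalyst that tolerates free N–H azoles (Pd(OAc)2/SPhos, aqueous K3PO4 4 equiv, THF, 60 °C) to give 7 in one operation. This fallback makes no new compound (F0).

**Step 3 (least risky).** The risks are poor solubility of the waxy C22 compound in methanol and base-induced side reactions of the free 2-formylpyrrole on long exposure. The fallback sets out from 5 and returns at 7. It avoids any N-acyl aldehyde by introducing the formyl group last. Borane 5 is coupled with commercial 3-bromo-1-(triisopropylsilyl)-1H-pyrrole (Pd(dppf)Cl2, K3PO4, DMF/THF, 60 °C) to give 3-docosyl-1-(triisopropylsilyl)-1H-pyrrole F3. TBAF in THF at rt removes the silyl group to give 3-docosyl-1H-pyrrole F4. Vilsmeier–Haack formylation (POCl3, DMF, 1,2-dichloroethane, 0 °C → rt) is expected to go mainly at C2, next to the alkyl group, giving N-[(3-docosyl-1H-pyrrol-2-yl)methylidene]-N-methylmethanaminium chloride F5. Hydrolysis with aqueous NaOAc gives 7. The minor regioisomer 4-docosyl-1H-pyrrole-2-carbaldehyde F6 is removed by chromatography; this regioisomer problem is why the approach is a fallback and not the main route.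

## Further compounds

F1 | step 2 | 1-docosyne (docos-1-yne) | C#CCCCCCCCCCCCCCCCCCCCC
F2 | step 2 | tert-butyl 3-(docos-1-yn-1-yl)-2-formyl-1H-pyrrole-1-carboxylate | CCCCCCCCCCCCCCCCCCCCC#Cc1ccn(C(=O)OC(C)(C)C)c1C=O
F0 | step 1 | none | none
F3 | step 3 | 3-docosyl-1-(triisopropylsilyl)-1H-pyrrole | CCCCCCCCCCCCCCCCCCCCCCc1ccn([Si](C(C)C)(C(C)C)C(C)C)c1
F4 | step 3 | 3-docosyl-1H-pyrrole | CCCCCCCCCCCCCCCCCCCCCCc1cc[nH]c1
F5 | step 3 | N-[(3-docosyl-1H-pyrrol-2-yl)methylidene]-N-methylmethanaminium chloride | CCCCCCCCCCCCCCCCCCCCCCc1cc[nH]c1C=[N+](C)C.[Cl-]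
F6 | step 3 | 4-docosyl-1H-pyrrole-2-carbaldehyde | CCCCCCCCCCCCCCCCCCCCCCc1c[nH]c(C=O)c1
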